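## The problem

CNP0254933.0 is a bibenzyl in which a hexasubstituted benzoic acid ring A (C1 CO2H, C2 OMe, C3 prenyl, C4 OH, C5 prenyl, C6 CH2) is joined through a saturated two-carbon bridge (Cα on C6, Cβ on ring B) to a 4-hydroxyphenyl ring B. The molecule has no stereocentre and both prenyl double bonds are trisubstituted, so the task is one of regiochemistry and functional-group tolerance only. Six substituents of five kinds must be placed around ring A, the two ring oxygens must be told apart (methyl ether at C2, free phenol at C4), and two prenyl groups must flank the C4 oxygen. The prenyl groups rule out hydrogenation, so the bridge should not be made as a stilbene and reduced; next to a free phenol they also rule out strong acid, which closes chromans. The carboxyl group lies between two ortho substituents, so an ordinary ester there resists saponification, and the electron-rich free acid can lose CO2 on heating or in acid. The enabling feature is that C6 is ortho to C1: a methyl group at C6 of a benzoate is the one benzylic position whose anion is conjugated with the ester. Cα can therefore be made nucleophilic and joined to a benzylic halide that carries Cβ and ring B.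

## Retrosynthesis

**Target 20 to protected bibenzyl 18.** The last operation removes three groups: the silyl ethers on the C4 oxygen and on the ring B oxygen, and a 2-(trimethylsilyl)ethyl ester at C1. A simple alkyl ester at this doubly flanked position would need forcing saponification or a nucleophilic dealkylation that also threatens the C2 methyl ether. The silylethyl ester is instead cut by fluoride at silicon, two atoms away from the crowded carbonyl, and the same fluoride frees both phenols. The forward reaction only has to be followed by a cold, brief acidification.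

**18 to toluate 13 and benzyl bromide 16.** The Cα–Cβ bond is cut. Cutting C6–Cα would require a coupling at an aryl carbon flanked by a prenyl group and the carboxyl group. Cutting the bridge as an alkene would require a hydrogenation beside two prenyl groups. With the chosen cut, Cα is a carbanion stabilised by the ester (lithium dienolate 17) and Cβ is a primary benzylic electrophile. Ring A (13) and ring B (16) are complete before they meet. The forward step must deprotonate the C6 methyl group and not the CH2 groups of the prenyl chains.

**16 to alcohol 15 to aldehyde 14.** The C–Br bond and then a C–H bond are cut. The bromide is electron-rich and labile, so it is made last and under neutral conditions from 15, which comes from commercial 14 by reduction with NaBH4.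

**13 to diallyl arene 11 and 2-methylbut-2-ene 12.** The two prenyl C=C bonds are cut. A prenyl group cannot be delivered cleanly to a ring carbon of a resorcylate by direct alkylation, because O- and C-alkylation, mono- and di-substitution and double alkylation at C3 compete. An allyl group can be delivered with fixed regiochemistry by sigmatropic shift. Cross-metathesis with 12 then turns each allyl terminus into a prenyl terminus. The forward step needs a catalyst that tolerates silyl ethers and an ester.

**11 to phenol 10 to diol 9.** The O–CH3 bond at C2 and the O–Si bond at C4 are cut. The two hydroxyls of 9 differ sharply: the C4 hydroxyl is free and acidic, the C2 hydroxyl is hydrogen-bonded to the ester. Silylation therefore goes to C4 first and methylation to C2 second.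

**9 to bis(allyl ether) 5.** The C3–allyl and C5–allyl bonds are cut. Both come from one thermal operation on 5, a double Claisen rearrangement through phenols 6, 7 or 8. The C2 ether has only C3 as a free ortho carbon, and whichever ortho position the C4 ether takes, the last allyl group ends on the last free carbon.

**5 to mono-ether 4, then to ester 2, allyl bromide 3 and acid 1.** The two O–allyl bonds are cut one at a time, because the two hydroxyls of 2 react under different conditions. The free C4 hydroxyl is etherified first with one equivalent of 3 under mild conditions, and the chelated C2 hydroxyl of 4 is etherified afterwards in a dipolar solvent with heating. Each step then gives a single, defined ether, and 4 is also the point from which the two rearrangements could be run one after the other. Compound 2 is the silylethyl ester of commercial orsellinic acid 1, whose methyl group is the future Cα.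

## Roads not taken

**Alternative 1:** Ring A would be cut at C1–C6 and unrolled into a polyketide chain. Under mild base the diketo-dioxinone A1 would add its dioxinone α-carbon (future C1) to the terminal ketone (future C6), then dehydrate and enolise to benzodioxinone A2. The merits are real. No substitution on an arene is needed, the conditions are mild, and A2 has the C4 hydroxyl free while the C2 oxygen is tied to the carboxyl in the acetonide. That differentiates the two phenols for free, whereas the chosen plan spends steps 5 and 6 on it. The weak point is A1 itself. It carries one prenyl group on each of the two carbons between three carbonyl groups. Each of those carbons can be O-alkylated or alkylated twice, and the chain can also cyclise to a pyrone or in the other aldol direction. After the key step the acetonide must still be opened, C2 methylated selectively and the acid freed, which is about four steps against one in the chosen plan. Against the built-in phenol differentiation the chosen plan sets a bought aromatic ring, two C–C bonds formed by shifts of fixed regiochemistry, and a one-step end game.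

**Alternative 2:** Three ring bonds (C1–C2, C3–C4, C4–C5) would be cut. Irradiation of diazo ketoester A3 with methoxyalkyne A4 would trigger Wolff rearrangement, [2+2] cycloaddition, 4π ring opening and 6π closure to phenol A5 (Danheiser benzannulation). This is the most convergent ring construction of all. All six substituents arrive in one step, the polarisation of A4 fixes the methoxy group meta to the new hydroxyl, and the bridge and ring B are already in place. In convergence it is better than the chosen plan. Its weak points lie in the reactive intermediates and the precursors. The Wolff-rearranged species bears the ester on its cumulene carbon and has trisubstituted alkenes within reach, so intramolecular [2+2] and hetero-diene pathways compete with the wanted cycloaddition. A4 is an acid-sensitive alkoxyalkyne with a skipped ene-yne, and A3 needs a multistep synthesis. A5 is a hindered methyl ester, so the ester-cleavage problem returns at the end. The chosen plan sets against this ground-state reactions only, prenyl groups that are never exposed to an electrophilic intermediate, and an ester designed for its removal.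

**Alternative 3:** The C6–Cα and C1–carboxyl bonds would be cut. Iodine–magnesium exchange on the 2-iodoaryl sulfonate A6 with iPrMgCl and loss of sulfonate would create a C1–C6 triple bond in ring A. Grignard reagent A7 would add at C6, and carboxylation at C1 would give acid A8. The acid arrives free, so no ester has to be cleaved. In that respect this road is better, and the chosen plan answers with the fluoride-labile ester. The regiochemistry of addition is also well founded, since the C2 methoxy group directs the nucleophile to the distal carbon. The difficulties are A6 and the reactive intermediate. A6 is a pentasubstituted benzene with three different oxygen functions, an iodine and two prenyl groups, and it is harder to make than 13. The strained triple bond sits beside the C5 prenyl group, whose allylic hydrogens invite an intramolecular ene reaction. Addition of a primary alkylmagnesium to such a species is less dependable than the alkylation of a stabilised carbanion. The chosen plan forms the same bridge from a conjugated anion by a reaction type with direct precedent on 2-alkoxy-6-methylbenzoates.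

Key step: step 10

## Route

Remark on the chemistry: 20 has no stereocentre and no stereogenic double bond, so no SMILES string needs a stereo descriptor. Ring A keeps the numbering C1 (carboxyl carbon) to C6 (bridge-bearing carbon) in every intermediate.

Step 1
Reactants: 1 2,4-dihydroxy-6-methylbenzoic acid (orsellinic acid)
Product: 2 2-(trimethylsilyl)ethyl 2,4-dihydroxy-6-methylbenzoate
Conditions: Me3SiCH2CH2OH (1.0 equiv), PPh3, DIAD, THF, 0 °C to rt
Reagents that add atoms: 2-(trimethylsilyl)ethanol, C[Si](C)(C)CCO
Why: Mitsunobu esterification: the alcohol is activated as its oxyphosphonium salt and the carboxylate, far more acidic than either phenol, is the nucleophile, so the acid is esterified without phenol protection and without heating a decarboxylation-prone acid.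

Step 2
Reactants: 2 2-(trimethylsilyl)ethyl 2,4-dihydroxy-6-methylbenzoate; 3 3-bromoprop-1-ene (allyl bromide)
Product: 4 2-(trimethylsilyl)ethyl 2-hydroxy-6-methyl-4-(prop-2-enyloxy)benzoate
Conditions: allyl bromide (1.05 equiv), K2CO3 (1.1 equiv), acetone, rt
Reagents that add atoms: none
Why: Williamson ether synthesis: with one equivalent of 3 and a mild base only the free, more acidic C4 phenol is alkylated, because the C2 phenol is held in a hydrogen bond to the ester carbonyl and does not react in acetone at room temperature.

Step 3
Reactants: 4 2-(trimethylsilyl)ethyl 2-hydroxy-6-methyl-4-(prop-2-enyloxy)benzoate; 3 3-bromoprop-1-ene (allyl bromide)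
Product: 5 2-(trimethylsilyl)ethyl 6-methyl-2,4-bis(prop-2-enyloxy)benzoate
Conditions: allyl bromide (1.5 equiv), K2CO3, DMF, 60 °C
Reagents that add atoms: none
Why: Williamson ether synthesis on the chelated C2 phenol, which needs the dipolar solvent and gentle heating; the silylethyl ester is inert to K2CO3 and the C4 ether already in place is unaffected.

Step 4
Reactants: 5 2-(trimethylsilyl)ethyl 6-methyl-2,4-bis(prop-2-enyloxy)benzoate
Product: 9 2-(trimethylsilyl)ethyl 2,4-dihydroxy-6-methyl-3,5-di(prop-2-enyl)benzoate, via C3-allyl C4-allyl ether 6 (not isolated), via C5-allyl C2-allyl ether 7 (not isolated), via C3-allyl C2-allyl ether 8 (not isolated)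
Conditions: PhNEt2, 195 °C, sealed tube
Reagents that add atoms: none
Why: Double aromatic Claisen rearrangement ([3,3] shift, then enolisation): the C2 ether delivers to its only free ortho carbon C3 (giving 6) and the C4 ether to C5 or C3 (giving 7 or 8). In each case the remaining ether is led to the last free carbon, for 8 by para-Claisen migration (ortho-dienone, then Cope shift), so all paths should converge on 9.

Step 5
Reactants: 9 2-(trimethylsilyl)ethyl 2,4-dihydroxy-6-methyl-3,5-di(prop-2-enyl)benzoate
Product: 10 2-(trimethylsilyl)ethyl 4-(tert-butyldimethylsilyloxy)-2-hydroxy-6-methyl-3,5-di(prop-2-enyl)benzoate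
Conditions: TBSCl, imidazole, DMF, rt
Reagents that add atoms: tert-butyldimethylsilyl chloride, CC(C)(C)[Si](C)(C)Cl
Why: Silyl ether formation selects the C4 hydroxyl, which is free and the more acidic (para to the ester), whereas the C2 hydroxyl is locked in a hydrogen bond to the ester carbonyl and should not react under these conditions.

Step 6
Reactants: 10 2-(trimethylsilyl)ethyl 4-(tert-butyldimethylsilyloxy)-2-hydroxy-6-methyl-3,5-di(prop-2-enyl)benzoate
Product: 11 2-(trimethylsilyl)ethyl 4-(tert-butyldimethylsilyloxy)-2-methoxy-6-methyl-3,5-di(prop-2-enyl)benzoate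
Conditions: MeI, K2CO3, acetone, 50 °C
Reagents that add atoms: iodomethane, CI
Why: Williamson methylation of the chelated C2 phenol; the C4 silyl ether is shielded by two ortho allyl groups and the medium is anhydrous and non-hydroxylic, so it should stay in place, and the silylethyl ester is untouched.

Step 7
Reactants: 11 2-(trimethylsilyl)ethyl 4-(tert-butyldimethylsilyloxy)-2-methoxy-6-methyl-3,5-di(prop-2-enyl)benzoate; 12 2-methylbut-2-ene
Product: 13 2-(trimethylsilyl)ethyl 4-(tert-butyldimethylsilyloxy)-2-methoxy-6-methyl-3,5-bis(3-methylbut-2-enyl)benzoate
Conditions: second-generation Grubbs catalyst RuCl2(=CHPh)(PCy3)(H2IMes) (5 mol %), 2-methylbut-2-ene (large excess), CH2Cl2, 40 °C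
Reagents that add atoms: none
Why: Olefin cross-metathesis: each terminal allyl group exchanges its CH2 terminus for the isopropylidene unit of 12 and propene leaves. The trisubstituted prenyl double bonds are poor metathesis substrates, so the reaction should stop there, and no E/Z question arises.

Step 8
Reactants: 14 4-(tert-butyldimethylsilyloxy)benzaldehyde
Product: 15 [4-(tert-butyldimethylsilyloxy)phenyl]methanol
Conditions: NaBH4, MeOH, 0 °C
Reagents that add atoms: none
Why: NaBH4 reduction of an aryl aldehyde to the benzylic alcohol; a short reaction at 0 °C leaves the aryl silyl ether intact.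

Step 9
Reactants: 15 [4-(tert-butyldimethylsilyloxy)phenyl]methanol
Product: 16 4-(tert-butyldimethylsilyloxy)benzyl bromide
Conditions: CBr4, PPh3, CH2Cl2, 0 °C
Reagents that add atoms: tetrabromomethane, BrC(Br)(Br)Br
Why: Appel reaction: the alcohol is activated as its oxyphosphonium salt and displaced by bromide under neutral conditions, so no acid is present to cleave the silyl ether. The electron-rich bromide is passed through a short pad and used at once.

Step 10
Reactants: 13 2-(trimethylsilyl)ethyl 4-(tert-butyldimethylsilyloxy)-2-methoxy-6-methyl-3,5-bis(3-methylbut-2-enyl)benzoate; 16 4-(tert-butyldimethylsilyloxy)benzyl bromide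
Product: 18 2-(trimethylsilyl)ethyl 4-(tert-butyldimethylsilyloxy)-6-{2-[4-(tert-butyldimethylsilyloxy)phenyl]ethyl}-2-methoxy-3,5-bis(3-methylbut-2-enyl)benzoate, via benzylic lithium dienolate 17 (not isolated)
Conditions: LiN(iPr)2 (1.05 equiv), THF, −78 °C; then 16, −78 to −40 °C
Reagents that add atoms: none
Why: LiN(iPr)2, pre-complexed to the ester carbonyl, removes a proton from the C6 methyl group of 13, the only benzylic position whose anion is conjugated with the ester, to give 17, a lithium dienolate of ortho-quinodimethane type. 17 attacks the primary benzylic carbon of 16 in an SN2 displacement of bromide, which forms the Cα–Cβ bond and restores the aromatic ring, so the bridge arrives saturated and no hydrogenation is needed beside the prenyl groups. The closest known reaction type is the lateral lithiation of 2-alkoxy-6-methylbenzoates with lithium amides followed by alkylation with benzylic halides. No ring is closed and no stereocentre is formed. The selectivity needed is deprotonation at the C6 methyl group and not at the benzylic-allylic CH2 groups on C3 and C5; these are meta to the ester, gain no enolate stabilisation and are not reached by the ester-bound LiN(iPr)2, so kinetic deprotonation at −78 °C should favour C6. Attack of 17 on the ester of a second molecule is held back by the two ortho substituents and the bulky silylethoxy group, and a second alkylation by the use of barely more than one equivalent of base and by the greater hindrance of the new methylene. Both aryl silyl ethers and the silylethyl ester are inert to LiN(iPr)2 at this temperature, and neither silyl ether is ortho to the carbanion, so no silyl migration is expected.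

Step 11
Reactants: 18 2-(trimethylsilyl)ethyl 4-(tert-butyldimethylsilyloxy)-6-{2-[4-(tert-butyldimethylsilyloxy)phenyl]ethyl}-2-methoxy-3,5-bis(3-methylbut-2-enyl)benzoate
Product: 20 4-hydroxy-6-[2-(4-hydroxyphenyl)ethyl]-2-methoxy-3,5-bis(3-methylbut-2-enyl)benzoic acid (CNP0254933.0), via bisphenol silylethyl ester 19 (not isolated)
Conditions: Bu4NF (6 equiv), THF, 0 °C to rt; then cold dilute HCl to pH 3–4
Reagents that add atoms: none
Why: Fluoride-mediated global deprotection: fluoride cleaves both aryl O–Si bonds to give 19 and then attacks the trimethylsilyl group of the ester, which fragments to ethene, Me3SiF and the carboxylate (β-elimination), a cleavage that does not depend on access to the hindered carbonyl. Brief cold acidification should free the acid without closing chromans or losing CO2.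

## Compound list

1 | 2,4-dihydroxy-6-methylbenzoic acid (orsellinic acid) | Cc1cc(O)cc(O)c1C(=O)O | starting material
2 | 2-(trimethylsilyl)ethyl 2,4-dihydroxy-6-methylbenzoate | Cc1cc(O)cc(O)c1C(=O)OCC[Si](C)(C)C | intermediate
3 | 3-bromoprop-1-ene (allyl bromide) | C=CCBr | starting material
4 | 2-(trimethylsilyl)ethyl 2-hydroxy-6-methyl-4-(prop-2-enyloxy)benzoate | Cc1cc(OCC=C)cc(O)c1C(=O)OCC[Si](C)(C)C | intermediate
5 | 2-(trimethylsilyl)ethyl 6-methyl-2,4-bis(prop-2-enyloxy)benzoate | Cc1cc(OCC=C)cc(OCC=C)c1C(=O)OCC[Si](C)(C)C | intermediate
6 | 2-(trimethylsilyl)ethyl 2-hydroxy-6-methyl-3-(prop-2-enyl)-4-(prop-2-enyloxy)benzoate | Cc1cc(OCC=C)c(CC=C)c(O)c1C(=O)OCC[Si](C)(C)C | intermediate (not isolated)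
7 | 2-(trimethylsilyl)ethyl 4-hydroxy-6-methyl-5-(prop-2-enyl)-2-(prop-2-enyloxy)benzoate | Cc1c(CC=C)c(O)cc(OCC=C)c1C(=O)OCC[Si](C)(C)C | intermediate (not isolated)
8 | 2-(trimethylsilyl)ethyl 4-hydroxy-6-methyl-3-(prop-2-enyl)-2-(prop-2-enyloxy)benzoate | Cc1cc(O)c(CC=C)c(OCC=C)c1C(=O)OCC[Si](C)(C)C | intermediate (not isolated)
9 | 2-(trimethylsilyl)ethyl 2,4-dihydroxy-6-methyl-3,5-di(prop-2-enyl)benzoate | Cc1c(CC=C)c(O)c(CC=C)c(O)c1C(=O)OCC[Si](C)(C)C | intermediate
10 | 2-(trimethylsilyl)ethyl 4-(tert-butyldimethylsilyloxy)-2-hydroxy-6-methyl-3,5-di(prop-2-enyl)benzoate | Cc1c(CC=C)c(O[Si](C)(C)C(C)(C)C)c(CC=C)c(O)c1C(=O)OCC[Si](C)(C)C | intermediate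
11 | 2-(trimethylsilyl)ethyl 4-(tert-butyldimethylsilyloxy)-2-methoxy-6-methyl-3,5-di(prop-2-enyl)benzoate | COc1c(CC=C)c(O[Si](C)(C)C(C)(C)C)c(CC=C)c(C)c1C(=O)OCC[Si](C)(C)C | intermediate
12 | 2-methylbut-2-ene | CC=C(C)C | starting material
13 | 2-(trimethylsilyl)ethyl 4-(tert-butyldimethylsilyloxy)-2-methoxy-6-methyl-3,5-bis(3-methylbut-2-enyl)benzoate | COc1c(CC=C(C)C)c(O[Si](C)(C)C(C)(C)C)c(CC=C(C)C)c(C)c1C(=O)OCC[Si](C)(C)C | intermediate
14 | 4-(tert-butyldimethylsilyloxy)benzaldehyde | CC(C)(C)[Si](C)(C)Oc1ccc(C=O)cc1 | starting material
15 | [4-(tert-butyldimethylsilyloxy)phenyl]methanol | CC(C)(C)[Si](C)(C)Oc1ccc(CO)cc1 | intermediate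
16 | 4-(tert-butyldimethylsilyloxy)benzyl bromide | CC(C)(C)[Si](C)(C)Oc1ccc(CBr)cc1 | intermediate
17 | 2-(trimethylsilyl)ethyl 4-(tert-butyldimethylsilyloxy)-6-(lithiomethyl)-2-methoxy-3,5-bis(3-methylbut-2-enyl)benzoate (lithium dienolate of 13) | COc1c(CC=C(C)C)c(O[Si](C)(C)C(C)(C)C)c(CC=C(C)C)c(C[Li])c1C(=O)OCC[Si](C)(C)C | intermediate (not isolated)
18 | 2-(trimethylsilyl)ethyl 4-(tert-butyldimethylsilyloxy)-6-{2-[4-(tert-butyldimethylsilyloxy)phenyl]ethyl}-2-methoxy-3,5-bis(3-methylbut-2-enyl)benzoate | COc1c(CC=C(C)C)c(O[Si](C)(C)C(C)(C)C)c(CC=C(C)C)c(CCc2ccc(O[Si](C)(C)C(C)(C)C)cc2)c1C(=O)OCC[Si](C)(C)C | intermediate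
19 | 2-(trimethylsilyl)ethyl 4-hydroxy-6-[2-(4-hydroxyphenyl)ethyl]-2-methoxy-3,5-bis(3-methylbut-2-enyl)benzoate | COc1c(CC=C(C)C)c(O)c(CC=C(C)C)c(CCc2ccc(O)cc2)c1C(=O)OCC[Si](C)(C)C | intermediate (not isolated)
20 | 4-hydroxy-6-[2-(4-hydroxyphenyl)ethyl]-2-methoxy-3,5-bis(3-methylbut-2-enyl)benzoic acid (CNP0254933.0) | COc1c(CC=C(C)C)c(O)c(CC=C(C)C)c(CCc2ccc(O)cc2)c1C(=O)O | target

## Step count and least certain steps

Total step count: 11. Longest linear sequence: 9 steps (steps 1 to 7, then 10 and 11). Steps 8 and 9 form the short second branch.

**Step 10 (key step).** The most likely failure is slow or misdirected deprotonation. The C6 methyl group of 13 is flanked by the C5 prenyl group and a twisted ester, so LiN(iPr)2 may instead attack the benzylic-allylic CH2 groups or the bromide, which would couple 16 to a stilbene. Over-alkylation of the new methylene is a second risk. The fallback forms the bridge before ring A is crowded, on a substrate of the type for which the precedent was set. It sets out from 5, which is deprotonated with LiN(iPr)2 in THF at −78 °C and alkylated with 16. This should give 2-(trimethylsilyl)ethyl 6-{2-[4-(tert-butyldimethylsilyloxy)phenyl]ethyl}-2,4-bis(prop-2-enyloxy)benzoate F1. Heating as in step 4 should give the 3,5-diallyl-2,4-dihydroxy ester F2. Silylation as in step 5 gives the C4 silyl ether F3, and methylation as in step 6 gives the C2 methyl ether F4. Cross-metathesis of F4 with 12 as in step 7 comes back to the route at 18. The main route is preferred because it joins two finished fragments and does not carry ring B through the thermal step.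

**Step 4.** The most likely failure is incomplete convergence. If the C4 allyl group takes C3 first (compound 8), the para migration of the second group may stall. Long heating may also cyclise ortho-allylphenols to dihydrobenzofurans or cost the silylethyl ester its ethene. The fallback runs the two rearrangements one at a time, each with a shorter heating period. It sets out from 4, the mono-ether that the route already isolates. Heating 4 should place the allyl group at C3, the position favoured when the C2 hydroxyl is chelated to the ester, giving 2-(trimethylsilyl)ethyl 2,4-dihydroxy-6-methyl-3-(prop-2-enyl)benzoate F5. A second allylation at the free C4 hydroxyl (3, K2CO3, acetone) gives 6, isolated in this variant. Its rearrangement can reach only C5 and comes back to the route at 9.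

**Step 6.** The most likely failure is loss or intermolecular transfer of the aryl silyl group under K2CO3, followed by methylation of the C4 oxygen. The fallback masks C4 as an acetal during the methylation. It sets out from 9. MOMCl and iPr2NEt in CH2Cl2 should give the 4-(methoxymethoxy) compound F6. MeI and K2CO3 in DMF give its C2 methyl ether F7. HCl in MeOH, which terminal allyl groups tolerate where prenyl groups would not, frees the C4 phenol to give 2-(trimethylsilyl)ethyl 4-hydroxy-2-methoxy-6-methyl-3,5-di(prop-2-enyl)benzoate F8. Silylation of F8 with TBSCl and imidazole comes back to the route at 11.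

**Step 9.** The most likely failure is ionisation of the electron-rich benzylic bromide during isolation, leading to hydrolysis or oligomerisation. The fallback sets out from 15 and makes the less ionisable 4-(tert-butyldimethylsilyloxy)benzyl chloride F9 (MsCl, Et3N, then LiCl). F9 can be purified and stored, and it alkylates 17 at −78 to 0 °C to come back to the route at 18.

**Step 1.** The most likely failure is competing etherification of the C4 phenol by the activated alcohol. The fallback activates the carboxyl group instead of the alcohol. It sets out from 1, which is condensed with acetone ((CF3CO)2O, CF3CO2H) to give 7-hydroxy-2,2,5-trimethyl-1,3-benzodioxin-4-one F10. Opening F10 with sodium 2-(trimethylsilyl)ethoxide in THF comes back to the route at 2.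

## Further compounds

F1 | step 10 | 2-(trimethylsilyl)ethyl 6-{2-[4-(tert-butyldimethylsilyloxy)phenyl]ethyl}-2,4-bis(prop-2-enyloxy)benzoate | C=CCOc1cc(OCC=C)c(C(=O)OCC[Si](C)(C)C)c(CCc2ccc(O[Si](C)(C)C(C)(C)C)cc2)c1
F2 | step 10 | 2-(trimethylsilyl)ethyl 6-{2-[4-(tert-butyldimethylsilyloxy)phenyl]ethyl}-2,4-dihydroxy-3,5-di(prop-2-enyl)benzoate | Oc1c(CC=C)c(O)c(CC=C)c(CCc2ccc(O[Si](C)(C)C(C)(C)C)cc2)c1C(=O)OCC[Si](C)(C)C
F3 | step 10 | 2-(trimethylsilyl)ethyl 4-(tert-butyldimethylsilyloxy)-6-{2-[4-(tert-butyldimethylsilyloxy)phenyl]ethyl}-2-hydroxy-3,5-di(prop-2-enyl)benzoate | Oc1c(CC=C)c(O[Si](C)(C)C(C)(C)C)c(CC=C)c(CCc2ccc(O[Si](C)(C)C(C)(C)C)cc2)c1C(=O)OCC[Si](C)(C)C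
F4 | step 10 | 2-(trimethylsilyl)ethyl 4-(tert-butyldimethylsilyloxy)-6-{2-[4-(tert-butyldimethylsilyloxy)phenyl]ethyl}-2-methoxy-3,5-di(prop-2-enyl)benzoate | COc1c(CC=C)c(O[Si](C)(C)C(C)(C)C)c(CC=C)c(CCc2ccc(O[Si](C)(C)C(C)(C)C)cc2)c1C(=O)OCC[Si](C)(C)C
F5 | step 4 | 2-(trimethylsilyl)ethyl 2,4-dihydroxy-6-methyl-3-(prop-2-enyl)benzoate | Cc1cc(O)c(CC=C)c(O)c1C(=O)OCC[Si](C)(C)C
F6 | step 6 | 2-(trimethylsilyl)ethyl 2-hydroxy-4-(methoxymethoxy)-6-methyl-3,5-di(prop-2-enyl)benzoate | Cc1c(CC=C)c(OCOC)c(CC=C)c(O)c1C(=O)OCC[Si](C)(C)C
F7 | step 6 | 2-(trimethylsilyl)ethyl 2-methoxy-4-(methoxymethoxy)-6-methyl-3,5-di(prop-2-enyl)benzoate | COCOc1c(CC=C)c(C)c(C(=O)OCC[Si](C)(C)C)c(OC)c1CC=C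
F8 | step 6 | 2-(trimethylsilyl)ethyl 4-hydroxy-2-methoxy-6-methyl-3,5-di(prop-2-enyl)benzoate | COc1c(CC=C)c(O)c(CC=C)c(C)c1C(=O)OCC[Si](C)(C)C
F9 | step 9 | 4-(tert-butyldimethylsilyloxy)benzyl chloride | CC(C)(C)[Si](C)(C)Oc1ccc(CCl)cc1
F10 | step 1 | 7-hydroxy-2,2,5-trimethyl-1,3-benzodioxin-4-one | Cc1cc(O)cc2OC(C)(C)OC(=O)c12
A1 | alternative 1 | 6-{1-[4-(tert-butyldimethylsilyloxy)phenyl]-9-methyl-4-(3-methylbut-2-enyl)-3,5-dioxodec-8-en-6-yl}-2,2-dimethyl-1,3-dioxin-4-one (mixture of epimers and enol forms) | CC1(C)OC(=O)C=C(O1)C(CC=C(C)C)C(=O)C(CC=C(C)C)C(=O)CCc1ccc(O[Si](C)(C)C(C)(C)C)cc1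
A2 | alternative 1 | 7-hydroxy-2,2-dimethyl-6,8-bis(3-methylbut-2-enyl)-5-{2-[4-(tert-butyldimethylsilyloxy)phenyl]ethyl}-1,3-benzodioxin-4-one | CC1(C)OC(=O)c2c(O1)c(CC=C(C)C)c(O)c(CC=C(C)C)c2CCc1ccc(O[Si](C)(C)C(C)(C)C)cc1
A3 | alternative 2 | methyl 2-diazo-8-methyl-3-oxo-4-{2-[4-(tert-butyldimethylsilyloxy)phenyl]ethyl}nona-4,7-dienoate (geometry of the C4 double bond left open) | COC(=O)C(=[N+]=[N-])C(=O)C(CCc1ccc(O[Si](C)(C)C(C)(C)C)cc1)=CCC=C(C)C
A4 | alternative 2 | 1-methoxy-5-methylhex-4-en-1-yne | COC#CCC=C(C)C
A5 | alternative 2 | methyl 4-hydroxy-2-methoxy-3,5-bis(3-methylbut-2-enyl)-6-{2-[4-(tert-butyldimethylsilyloxy)phenyl]ethyl}benzoate | COC(=O)c1c(OC)c(CC=C(C)C)c(O)c(CC=C(C)C)c1CCc2ccc(O[Si](C)(C)C(C)(C)C)cc2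
A6 | alternative 3 | 5-(tert-butyldimethylsilyloxy)-2-iodo-3-methoxy-4,6-bis(3-methylbut-2-enyl)phenyl 4-chlorobenzenesulfonate | COc1c(I)c(OS(=O)(=O)c2ccc(Cl)cc2)c(CC=C(C)C)c(O[Si](C)(C)C(C)(C)C)c1CC=C(C)C
A7 | alternative 3 | {2-[4-(tert-butyldimethylsilyloxy)phenyl]ethyl}magnesium bromide | CC(C)(C)[Si](C)(C)Oc1ccc(CC[Mg]Br)cc1
A8 | alternative 3 | 4-(tert-butyldimethylsilyloxy)-2-methoxy-3,5-bis(3-methylbut-2-enyl)-6-{2-[4-(tert-butyldimethylsilyloxy)phenyl]ethyl}benzoic acid | COc1c(C(=O)O)c(CCc2ccc(O[Si](C)(C)C(C)(C)C)cc2)c(CC=C(C)C)c(O[Si](C)(C)C(C)(C)C)c1CC=C(C)C
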